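**Retrosynthetic overview**
1. Target 12 comes from octa-O-benzyl dimer ester 10 by saponification and hydrogenolysis. No ring is built: rings A, B and C of both flavan units come intact from (−)-epicatechin 1, so there is no ring-forming order.
2. Interflavan C4–C8 bond of 10: Friedel–Crafts-type addition of C8 of lower unit 8 to the C4 cation 9 generated from the free-3-OH acetal 3.
3. Key C4–CH2CO2Me bond of 8: intermolecular Mukaiyama–Michael addition of silyl ketene acetal 5 to the quinone-methide cation 6 (from 3-O-acetate 4) on the β-face, then 3-O-deacetylation.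
4. 3 comes from 1 by per-O-benzylation and DDQ oxidation at C4 in the presence of 2-ethoxyethanol; 3 is the upper-unit electrophile as such and, as its acetate 4, the electrophile of the key step.

Assumption: (−)-epicatechin (bulk tea/cocoa isolate) and silyl ketene acetal 5 are taken as inexpensive catalogue chemicals. Flavan numbering is used in short names, and β means the face opposite to the 2-aryl and 3-oxygen groups of epicatechin.

**Step 1**
Reactants: 1 (−)-epicatechin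
Product: 2 5,7,3',4'-tetra-O-benzyl-(−)-epicatechin [(2R,3R)-5,7-bis(benzyloxy)-2-[3,4-bis(benzyloxy)phenyl]-3,4-dihydro-2H-chromen-3-ol]
Conditions: BnBr (4.4 equiv), K2CO3 (5 equiv), DMF, 0 °C → rt
Reagents that add atoms: benzyl bromide, BrCc1ccccc1
Why: Williamson ether synthesis; K2CO3 deprotonates only the four phenols, so the secondary 3-OH and both stereocentres are untouched.

**Step 2**
Reactants: 2 5,7,3',4'-tetra-O-benzyl-(−)-epicatechin
Product: 3 4β-(2-ethoxyethoxy)-5,7,3',4'-tetra-O-benzyl-(−)-epicatechin [(2R,3R,4S); 3,4-trans]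
Conditions: DDQ (2 equiv), 2-ethoxyethanol (5 equiv), CH2Cl2, rt
Reagents that add atoms: 2-ethoxyethanol, CCOCCO
Why: DDQ benzylic oxidation (hydride abstraction from the oxygen-activated C4–H) with trapping by the alcohol on the β-face, anti to the 2-aryl and 3-OH groups, sets C4 as 4S.

**Step 3**
Reactants: 3 4β-(2-ethoxyethoxy)-5,7,3',4'-tetra-O-benzyl-(−)-epicatechin
Product: 4 3-O-acetyl-4β-(2-ethoxyethoxy)-5,7,3',4'-tetra-O-benzyl-(−)-epicatechin [(2R,3R,4S)]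
Conditions: Ac2O, pyridine, DMAP (cat.), rt
Reagents that add atoms: acetic anhydride, CC(=O)OC(C)=O
Why: DMAP-catalysed acylation of the secondary alcohol; the acetate prevents O-silylation by the silyl ketene acetal in the next step and shields the α-face there by neighbouring-group participation.

**Step 4**
Reactants: 4 3-O-acetyl-4β-(2-ethoxyethoxy)-5,7,3',4'-tetra-O-benzyl-(−)-epicatechin; 5 tert-butyl[(1-methoxyethenyl)oxy]dimethylsilane
Product: 7 methyl 2-[(2R,3R,4S)-3-acetoxy-5,7-bis(benzyloxy)-2-[3,4-bis(benzyloxy)phenyl]-3,4-dihydro-2H-chromen-4-yl]acetate, via 3-acetoxy quinone-methide oxocarbenium triflate 6 (not isolated)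
Conditions: 5 (3 equiv), TBSOTf (0.1 equiv), CH2Cl2, −78 → −40 °C; aq NaHCO3
Reagents that add atoms: none
Why: Mukaiyama–Michael reaction: the silyl triflate ionises the C4 acetal to ion pair 6, a ring-A para-quinone-methide oxocarbenium, and the far more nucleophilic silyl ketene acetal 5 adds to its exocyclic carbon C4 on the β-face, anti to the participating 3-OAc and the 2-aryl group, setting the new stereocentre as 4S (3,4-trans).

**Step 5**
Reactants: 7 methyl 2-[(2R,3R,4S)-3-acetoxy-5,7-bis(benzyloxy)-2-[3,4-bis(benzyloxy)phenyl]-3,4-dihydro-2H-chromen-4-yl]acetate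
Product: 8 methyl 2-[(2R,3R,4S)-5,7-bis(benzyloxy)-2-[3,4-bis(benzyloxy)phenyl]-3-hydroxy-3,4-dihydro-2H-chromen-4-yl]acetate
Conditions: K2CO3 (0.3 equiv), MeOH/THF (1:1), 0 °C → rt
Reagents that add atoms: none
Why: Base-catalysed transesterification (Zemplén-type methanolysis) removes the acetate as methyl acetate, while exchange at the methyl ester is degenerate and no stereocentre is epimerisable.

**Step 6**
Reactants: 8 methyl 2-[(2R,3R,4S)-5,7-bis(benzyloxy)-2-[3,4-bis(benzyloxy)phenyl]-3-hydroxy-3,4-dihydro-2H-chromen-4-yl]acetate; 3 4β-(2-ethoxyethoxy)-5,7,3',4'-tetra-O-benzyl-(−)-epicatechin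
Product: 10 methyl 2-[(2R,3R,4S)-5,7-bis(benzyloxy)-8-[(2R,3R,4R)-5,7-bis(benzyloxy)-2-[3,4-bis(benzyloxy)phenyl]-3-hydroxy-3,4-dihydro-2H-chromen-4-yl]-2-[3,4-bis(benzyloxy)phenyl]-3-hydroxy-3,4-dihydro-2H-chromen-4-yl]acetate, via 3-hydroxy quinone-methide oxocarbenium triflate 9 (not isolated)
Conditions: 8 (2.0 equiv, excess recovered), 3 (1.0 equiv, added slowly), TMSOTf (0.2 equiv), CH2Cl2, −78 → −30 °C; aq NaHCO3
Reagents that add atoms: none
Why: Friedel–Crafts alkylation: acid-catalysed loss of 2-ethoxyethanol from 3 gives cation 9, and the most nucleophilic ring-A position C8 of 8 attacks its C4 on the β-face, anti to the 2-aryl and 3-hydroxy groups that both lie on the α-face in the epicatechin series, setting the interflavan stereocentre as 4R (4β→8, 3,4-trans).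

**Step 7**
Reactants: 10 the octa-O-benzyl dimer methyl ester
Product: 11 2-[(2R,3R,4S)-5,7-bis(benzyloxy)-8-[(2R,3R,4R)-5,7-bis(benzyloxy)-2-[3,4-bis(benzyloxy)phenyl]-3-hydroxy-3,4-dihydro-2H-chromen-4-yl]-2-[3,4-bis(benzyloxy)phenyl]-3-hydroxy-3,4-dihydro-2H-chromen-4-yl]acetic acid
Conditions: LiOH·H2O (5 equiv), THF/MeOH/H2O (3:1:1), rt; then 1 M HCl to pH 3–4, 0 °C
Reagents that add atoms: lithium hydroxide, [Li+].[OH-]
Why: Saponification of the methyl ester; with every phenol benzylated, no quinone-methide, retro-Michael or C2-epimerisation pathway is open under base, and the brief cold acidification avoids lactonisation onto the trans 3-OH.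

**Step 8**
Reactants: 11 the octa-O-benzyl dimer diol acid
Product: 12 2-[(2R,3R,4S)-2-(3,4-dihydroxyphenyl)-8-[(2R,3R,4R)-2-(3,4-dihydroxyphenyl)-3,5,7-trihydroxy-3,4-dihydro-2H-chromen-4-yl]-3,5,7-trihydroxy-3,4-dihydro-2H-chromen-4-yl]acetic acid [epicatechin-(4β→8)-4β-carboxymethylepicatechin, the target]
Conditions: H2 (1 atm), Pd(OH)2/C, THF/MeOH/H2O (20:20:1), rt; filtration, Sephadex LH-20
Reagents that add atoms: none
Why: Catalytic hydrogenolysis cleaves the eight benzyl ethers under neutral conditions without touching the interflavan C–C bond, the C2–O1 bonds or any stereocentre.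

**Compound list**
1 | (−)-epicatechin, (2R,3R) | C1c2c(O)cc(O)cc2O[C@H](c2ccc(O)c(O)c2)[C@@H]1O | starting material
2 | 5,7,3',4'-tetra-O-benzyl-(−)-epicatechin | C1c2c(OCc3ccccc3)cc(OCc3ccccc3)cc2O[C@H](c2ccc(OCc3ccccc3)c(OCc3ccccc3)c2)[C@@H]1O | intermediate
3 | 4β-(2-ethoxyethoxy)-5,7,3',4'-tetra-O-benzyl-(−)-epicatechin, (2R,3R,4S) | CCOCCO[C@H]1c2c(OCc3ccccc3)cc(OCc3ccccc3)cc2O[C@H](c2ccc(OCc3ccccc3)c(OCc3ccccc3)c2)[C@@H]1O | intermediate
4 | 3-O-acetyl-4β-(2-ethoxyethoxy)-5,7,3',4'-tetra-O-benzyl-(−)-epicatechin, (2R,3R,4S) | CCOCCO[C@H]1c2c(OCc3ccccc3)cc(OCc3ccccc3)cc2O[C@H](c2ccc(OCc3ccccc3)c(OCc3ccccc3)c2)[C@@H]1OC(C)=O | intermediate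
5 | tert-butyl[(1-methoxyethenyl)oxy]dimethylsilane (TBS ketene acetal of methyl acetate) | C=C(OC)O[Si](C)(C)C(C)(C)C | starting material
6 | C4 quinone-methide oxocarbenium triflate from 4 (C4=C4a, C7=O+Bn form; 2R,3R-3-acetoxy) | CC(=O)O[C@@H]1C=C2C(OCc3ccccc3)=CC(=[O+]Cc3ccccc3)C=C2O[C@@H]1c1ccc(OCc3ccccc3)c(OCc3ccccc3)c1.[O-]S(=O)(=O)C(F)(F)F | intermediate (not isolated)
7 | methyl 2-[(2R,3R,4S)-3-acetoxy-5,7-bis(benzyloxy)-2-[3,4-bis(benzyloxy)phenyl]-3,4-dihydro-2H-chromen-4-yl]acetate | COC(=O)C[C@H]1c2c(OCc3ccccc3)cc(OCc3ccccc3)cc2O[C@H](c2ccc(OCc3ccccc3)c(OCc3ccccc3)c2)[C@@H]1OC(C)=O | intermediate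
8 | methyl 2-[(2R,3R,4S)-5,7-bis(benzyloxy)-2-[3,4-bis(benzyloxy)phenyl]-3-hydroxy-3,4-dihydro-2H-chromen-4-yl]acetate | COC(=O)C[C@H]1c2c(OCc3ccccc3)cc(OCc3ccccc3)cc2O[C@H](c2ccc(OCc3ccccc3)c(OCc3ccccc3)c2)[C@@H]1O | intermediate
9 | C4 quinone-methide oxocarbenium triflate from 3 (C4=C4a, C7=O+Bn form; 2R,3R-3-hydroxy) | O[C@@H]1C=C2C(OCc3ccccc3)=CC(=[O+]Cc3ccccc3)C=C2O[C@@H]1c1ccc(OCc3ccccc3)c(OCc3ccccc3)c1.[O-]S(=O)(=O)C(F)(F)F | intermediate (not isolated)
10 | octa-O-benzyl-epicatechin-(4β→8)-4β-(methoxycarbonylmethyl)epicatechin (upper unit 2R,3R,4R; lower unit 2R,3R,4S) | COC(=O)C[C@H]1c2c(OCc5ccccc5)cc(OCc5ccccc5)c([C@H]3c4c(OCc5ccccc5)cc(OCc5ccccc5)cc4O[C@H](c4ccc(OCc5ccccc5)c(OCc5ccccc5)c4)[C@@H]3O)c2O[C@H](c2ccc(OCc5ccccc5)c(OCc5ccccc5)c2)[C@@H]1O | intermediate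
11 | octa-O-benzyl-epicatechin-(4β→8)-4β-carboxymethylepicatechin (diol acid) | OC(=O)C[C@H]1c2c(OCc5ccccc5)cc(OCc5ccccc5)c([C@H]3c4c(OCc5ccccc5)cc(OCc5ccccc5)cc4O[C@H](c4ccc(OCc5ccccc5)c(OCc5ccccc5)c4)[C@@H]3O)c2O[C@H](c2ccc(OCc5ccccc5)c(OCc5ccccc5)c2)[C@@H]1O | intermediate
12 | epicatechin-(4β→8)-4β-carboxymethylepicatechin (CNP0190976.1) | O=C(O)C[C@H]1c2c(O)cc(O)c([C@H]3c4c(O)cc(O)cc4O[C@H](c4ccc(O)c(O)c4)[C@@H]3O)c2O[C@H](c2ccc(O)c(O)c2)[C@@H]1O | target

**Step count and risks**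
Total steps: 8. Longest linear sequence: 8 steps (1 → 2 → 3 → 4 → 7 → 8 → 10 → 11 → 12); compound 3 is used a second time, as the electrophile, in step 6.

Most likely to fail, first: step 4. Silyl ketene acetals have less precedent at flavan C4 than allylsilanes or arenes. The fallback sets out from 4 and comes back to the route at 7. Hosomi–Sakurai allylation of 4 (allyltrimethylsilane, BF3·OEt2, CH2Cl2, −78 → 0 °C) gives 3-O-acetyl-4β-allyl-5,7,3',4'-tetra-O-benzyl-(−)-epicatechin F1. Lemieux–Johnson cleavage (OsO4 cat., NaIO4, 2,6-lutidine, dioxane/H2O) gives the C4 acetaldehyde F2. Pinnick oxidation (NaClO2, NaH2PO4, 2-methyl-2-butene, t-BuOH/H2O) gives the C4 acetic acid F3, and TMSCHN2 in toluene/MeOH methylates it to 7.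

Second: step 6. The uncapped electrophile can oligomerise, product 10 can react again, and some C6 attack is possible. The fallback sets out from 3 and comes back at 12, using a removable C8 blocking group on the electrophile. NBS (1.05 equiv, CH2Cl2, −78 → −20 °C) brominates 3 at C8 to give 8-bromo-4β-(2-ethoxyethoxy)-5,7,3',4'-tetra-O-benzyl-(−)-epicatechin F4, which cannot act as a nucleophile at C8. Coupling F4 with 8 (1:1, TMSOTf, CH2Cl2, −78 °C) gives the 8-bromo dimer ester F5. LiOH (THF/MeOH/H2O, then 1 M HCl) gives the 8-bromo diol acid F6. Hydrogenolysis with H2, Pd(OH)2/C and Et3N in THF/MeOH/H2O then removes the bromine together with the benzyl groups to give 12.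

Third: step 2. The DDQ oxidation gives moderate yields and can over-oxidise. The fallback sets out from 2 and comes back at 7 (key-step branch) and at 11 (coupling branch), replacing the oxidative acetal formation by a benzylic acetoxylation. Ac2O/pyridine converts 2 into 3-O-acetyl-5,7,3',4'-tetra-O-benzyl-(−)-epicatechin F7. Pb(OAc)4 in benzene at rt then acetoxylates C4 to give the 3,4β-di-O-acetate F8. F8 ionises under the silyl triflate conditions to the same 3-acetoxy cation as 4, so it takes the place of 4 in step 4 (giving 7). It also takes the place of 3 in step 6, where coupling with 8 gives the 3-O-acetyl dimer ester F9; the LiOH conditions of step 7 remove its acetate together with the methyl ester and give 11.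

**Further compounds**
F1 | step 4 | 3-O-acetyl-4β-allyl-5,7,3',4'-tetra-O-benzyl-(−)-epicatechin (2R,3R,4S) | C=CC[C@H]1c2c(OCc3ccccc3)cc(OCc3ccccc3)cc2O[C@H](c2ccc(OCc3ccccc3)c(OCc3ccccc3)c2)[C@@H]1OC(C)=O
F2 | step 4 | 2-[(2R,3R,4S)-3-acetoxy-5,7-bis(benzyloxy)-2-[3,4-bis(benzyloxy)phenyl]-3,4-dihydro-2H-chromen-4-yl]acetaldehyde | O=CC[C@H]1c2c(OCc3ccccc3)cc(OCc3ccccc3)cc2O[C@H](c2ccc(OCc3ccccc3)c(OCc3ccccc3)c2)[C@@H]1OC(C)=O
F3 | step 4 | 2-[(2R,3R,4S)-3-acetoxy-5,7-bis(benzyloxy)-2-[3,4-bis(benzyloxy)phenyl]-3,4-dihydro-2H-chromen-4-yl]acetic acid | OC(=O)C[C@H]1c2c(OCc3ccccc3)cc(OCc3ccccc3)cc2O[C@H](c2ccc(OCc3ccccc3)c(OCc3ccccc3)c2)[C@@H]1OC(C)=O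
F4 | step 6 | 8-bromo-4β-(2-ethoxyethoxy)-5,7,3',4'-tetra-O-benzyl-(−)-epicatechin | CCOCCO[C@H]1c2c(OCc3ccccc3)cc(OCc3ccccc3)c(Br)c2O[C@H](c2ccc(OCc3ccccc3)c(OCc3ccccc3)c2)[C@@H]1O
F5 | step 6 | 8-bromo analogue of 10 (bromine at C8 of the upper unit) | COC(=O)C[C@H]1c2c(OCc5ccccc5)cc(OCc5ccccc5)c([C@H]3c4c(OCc5ccccc5)cc(OCc5ccccc5)c(Br)c4O[C@H](c4ccc(OCc5ccccc5)c(OCc5ccccc5)c4)[C@@H]3O)c2O[C@H](c2ccc(OCc5ccccc5)c(OCc5ccccc5)c2)[C@@H]1O
F6 | step 6 | 8-bromo analogue of 11 (bromine at C8 of the upper unit) | OC(=O)C[C@H]1c2c(OCc5ccccc5)cc(OCc5ccccc5)c([C@H]3c4c(OCc5ccccc5)cc(OCc5ccccc5)c(Br)c4O[C@H](c4ccc(OCc5ccccc5)c(OCc5ccccc5)c4)[C@@H]3O)c2O[C@H](c2ccc(OCc5ccccc5)c(OCc5ccccc5)c2)[C@@H]1O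
F7 | step 2 | 3-O-acetyl-5,7,3',4'-tetra-O-benzyl-(−)-epicatechin | C1c2c(OCc3ccccc3)cc(OCc3ccccc3)cc2O[C@H](c2ccc(OCc3ccccc3)c(OCc3ccccc3)c2)[C@@H]1OC(C)=O
F8 | step 2 | 3,4β-di-O-acetyl-5,7,3',4'-tetra-O-benzyl-(−)-epicatechin (4β-acetoxy, 3,4-trans) | CC(=O)O[C@H]1c2c(OCc3ccccc3)cc(OCc3ccccc3)cc2O[C@H](c2ccc(OCc3ccccc3)c(OCc3ccccc3)c2)[C@@H]1OC(C)=O
F9 | step 2 | 3-O-acetyl analogue of 10 (acetate on the 3-OH of the upper unit) | COC(=O)C[C@H]1c2c(OCc5ccccc5)cc(OCc5ccccc5)c([C@H]3c4c(OCc5ccccc5)cc(OCc5ccccc5)cc4O[C@H](c4ccc(OCc5ccccc5)c(OCc5ccccc5)c4)[C@@H]3OC(C)=O)c2O[C@H](c2ccc(OCc5ccccc5)c(OCc5ccccc5)c2)[C@@H]1O
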